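Temperature is what separates these flasks: spring, summer and winter carry one charge for 12 h.

in all of them: substrate 1.2 M
- green: reagent 0.55 equiv; temperature 35 °C; run made earlier
- amber: reagent 2.2 equiv; temperature 60 °C; run made earlier
- spring: reagent 1.10 equiv; temperature 80 °C; time 12 h
- summer: reagent 1.10 equiv; temperature 40 °C; time 12 h
- winter: reagent 1.10 equiv; temperature 60 °C; time 12 h

- green (time / h: target / %): 15.0: 2.5; 30.0: 5.8; 50.0: 8.1; 60.0: 8.6; 72.0: 8.1; 96.0: 11.8; 120: 9.9
- amber (time / h: target / %): 4.00: 12.8; 8.00: 15.4; 15.0: 16.6; 20.0: 16.3; 25.0: 18.1; 30.0: 16.2

(readings scatter by 1 percentage point)

- the flask that comes out highest in amount of target, in percent of the substrate charged, or "all alike" when all lie within 1.5 percentage points (spring / summer / winter / all alike)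
- target at the end, in percent of the substrate charged, spring
- target at the end, in percent of the substrate charged, summer
- target at the end, in percent of the substrate charged, winter

- the numbers in the tables scatter by 1 percentage point (one standard deviation)

I go to logarithms and ask how many powers of ten of target one step of temperature is worth, the step from summer to winter being also the step from winter to spring. The early rates give a first answer. Green, at 35 °C, reads as 0.00193 h⁻¹ of the charge up to 30.0 h, and amber, at 60 °C, as 0.0320 h⁻¹ up to 4.00 h. Taking off the reagent ratio of 4.00 as first order and scaling the temperature gap to one step, I get 0.493 decades.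

But amber bends right after that reading, standing at 15.4% at 8.00 h, so I also compare where the runs stop. Green averages 9.60% from 60.0 h on and amber 16.8% from 15.0 h on, which is 0.194 decades. That figure is uncorrected for reagent, and I see no way to correct it. The asked time lies before green's stop and beyond amber's bend, so I trust neither answer by itself. I commit to their midpoint, 0.344 decades. This is the climb, the powers of ten of target gained per step of temperature at fixed charge and time, an apparent temperature coefficient, and it means a factor 2.21 per step.

For an anchor I keep summer on green's rate, scaled to 1.10 equiv and 40 °C with the rate answer: 6.16% at 12 h. Winter then gets 13.6% and spring 30.0%. Spring's figure stands above amber's stop, which troubles me, but amber ran at 60 °C and spring runs at 80 °C, so I keep it.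

The forecast, from the same runs, differs. It names winter, with 7.5% for spring, 7.5% for summer and 10.5% for winter, on the ground that the stops “lie far below the reagent limit, so I read them as equilibrium”. We part at the hot end, where I rank spring first.

Spring comes out highest, at 36.8%, over winter's 16.4% and summer's 7.14%.

    target ⇌ isomer of the product (K = 0.600, k = 0.00140 min⁻¹, Ea = 121 kJ mol⁻¹, ΔH = −62.0 kJ mol⁻¹)
    substrate + reagent → target (k = 8.40 × 10⁻⁴ M⁻¹ min⁻¹, Ea = 82.0 kJ mol⁻¹)
    substrate + 2 reagent → side product (k = 0.00150 M⁻² min⁻¹, Ea = 63.0 kJ mol⁻¹)
    (constants at 60 °C)

At 12.0 h, spring and winter hold side product at 30.0% and 30.3%. Carried from winter to a repeat of summer at 65 °C, the climb gives 20.0%, and that flask holds 20.2% of target.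

The earlier runs and the new flask come from a simulation on assumed constants, and the scatter is random.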